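## Analysis of the target

The target is a flavonol–flavan dimer: a 5,7-dihydroxy-2-(4-hydroxyphenyl)chroman-4-one unit (rings A and C, atoms O1, C2–C4, C4a–C8a; ring B on C2) and a 5″-hydroxy-2″-(4-hydroxyphenyl)chromane unit (rings A″ and C″, atoms O1″, C2″–C8a″; ring B″ on C2″) are joined by two bonds, C3–C8″ and C2–O7″. These two bonds, with C2–C3 and C7″–C8″, make the five-membered dihydrofuran ring D, cis-fused to ring C and annulated angularly on ring A″, so the core is a pentacyclic A/C/D/A″/C″ array carrying two 4-hydroxyphenyl groups. There are three stereocentres: C2 (R), a bis(aryloxy) ketal carbon that also bears ring B; C3 (R), a tertiary benzylic α-ketol carbon; and C2″ (S) of the flavan. C2 and C3 are adjacent and fully substituted, and their relative configuration is fixed by the cis fusion of rings C and D, whereas C2″ lies four bonds from C3 (C3–C8″–C8a″–O1″–C2″) across a flat arene and cannot steer them. The feature that the plan exploits is that C2, C3 and C4 are three neighbouring carbons at the carbonyl oxidation level (ketal, aryl carbinol, ketone), a vicinal tricarbonyl in disguise, and that ring D is what a phenol gives when it adds to two of them through its ortho carbon (C8″ to C3) and its oxygen (O7″ to C2). Sensitive groups are the five phenols on electron-rich rings (oxidation, base), the α-ketol next to a ketal (cleavage and ring contraction under base), and the two benzylic C–O arrays, the ketal at C2 and the ether C2″–O1″ (ionisation by strong acid, hydrogenolysis). The difficulty is threefold: two contiguous tetrasubstituted centres must be made at the hindered C8″ between two oxygens; ring A″ offers two nucleophilic carbons and two phenols, of which only the pair C8″/O7″ is wanted; and the configuration of the C2/C3 pair relative to the remote C2″ must come from a reagent.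

## Retrosynthetic reasoning

**18 to 17.** The five phenols are masked as benzyl ethers and the tertiary 3-OH is left free, since it is created in the key step. Benzyl ethers survive the acid, oxidant, hydride and fluoride used earlier and fall off in one neutral operation at the end. The forward step must cleave five aryl benzyl ethers without touching the benzylic ketal, the benzylic ether C2″–O1″ or the C4 ketone.

**17 to 9 and 15 (key disconnection).** The cut is through C3–C8″ and C2–O7″, the only two bonds that join the monomers and two of the five bonds of ring D. Both fusion stereocentres vanish. What remains is the flavan phenol 9, with one free OH at C7″, and the oxidised flavonol 15, a 2-methoxychromane-3,4-dione with a free, non-enolisable C3 carbonyl. A cut through only one of the two bonds would leave one quaternary centre to be built separately. In the forward direction C8″ must add to the C3 carbonyl and O7″ must replace the methoxy group at C2. This requires C8″ rather than C6″, C3 rather than C4, and one face of C3 irrespective of the distant C2″, which is why a chiral acid is used.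

**15 to 13, 11 and 10.** These are oxidation-level adjustments on the intact apigenin skeleton. 15 comes from flavonol 13 by a two-electron oxidation in methanol, which puts a methoxy group on C2 and turns C3 into a carbonyl. In methanol the dione rests as its C3 methyl hemiketal 14, a reversible adduct that gives the free dione 15 when the methanol is removed. The alkoxy group at C2 locks ring C as a six-membered ring. Flavonol 13 comes from flavone 11 by oxygenation of C3 through epoxide 12. Flavone 11 comes from 10 by benzylation. The flavone is benzylated before C3 is oxygenated because a flavonol cannot be protected selectively at every oxygen except O3, whereas 13 made this way has the 3-OH as its only free hydroxyl.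

**9 to 7 and 4.** The pattern needed in 9 (5″-O-benzyl, 7″-OH) is the reverse of what a 5,7-dihydroxy-4-oxo flavonoid gives on alkylation, where the chelated 5-OH stays free. The two oxygens are therefore told apart while the C4″ carbonyl is present (7″-O-silyl in 4). The carbonyl is then removed with the help of the 5″-OH (carbonate 5, quinone methide 6, phenol 7). Finally the freed 5″-OH is benzylated (8) and the silyl group is taken off.

**4 to 2 and 3; 2 to 1.** The C2″–aryl bond is cut. The forward reaction is a catalytic asymmetric conjugate addition of 3 to chromone 2. It sets C2″ (S), brings in the 4‴-O-benzyl group and runs without base, so the flavanone cannot racemise by ring opening. 2 comes from commercial 1 by silylation of the only unchelated phenol.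

## Alternatives that were turned down

**Alternative 1:** (textbook) Cut C3–C8″ alone as aryl anion plus ketone. The 8-bromo flavan A1 would undergo halogen–metal exchange and add to the C3 carbonyl of 15 to give carbinol A2. Global debenzylation and an acid-induced closure of ring D would follow. Turned down for three reasons. The aryllithium meets a ketone next to an uncontrolled C2 and far from C2″, so C3 is formed without any control. O7″ must be masked during the addition, so ring D can only be closed afterwards on a hexaphenol under acid, where the ketal and the C2″–O1″ ether are most at risk. Bromination, exchange and a separate cyclisation add steps for the same two bonds.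

**Alternative 2:** Cut the ketal bond C2–O1 and the C3–OH bond. This leads back to the 2-aryl-3-aroylbenzofuran A3, a flavan with an aromatic furan on C7″/C8″. The forward key step is epoxidation of the furan C2=C3 bond with capture of the C2 cation by the ortho hydroxyl of the aroyl group, which would give 17. Turned down because the furan double bond is tetrasubstituted, part of an aromatic ring and conjugated to the aroyl carbonyl, so it is a poor partner for electrophilic oxidants in a molecule full of electron-rich rings. The face of a flat heteroarene far from C2″ would have to be chosen by a chiral oxidant. A3 itself needs a regioselective furan annulation of an unsymmetrical 1,3-diketone and would cost about as many steps as the whole route below.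

**Alternative 3:** Form ring D first on phloroglucinol and build ring C″ last. Annulation of 15 with phloroglucinol would give the tetracycle A4 without any regiochemical question. Ring C″ would then be made by cycloaddition of an ortho-quinone methide derived from A4 with 4-benzyloxystyrene under a chiral acid. Turned down because the symmetry that helps in the first annulation is lost in the second. A4 has two different phenols and two different free ring carbons, so the pyran can be fused in three ways, and the wanted one uses the most hindered phenol, next to the quaternary C3. A second catalyst-controlled stereochemical event would also be placed late, on the most valuable intermediate.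

Key step: step 8

Remarks on the chemistry (assumptions):
- The sense of induction of (R)-t-BuPyOx in step 2 is assigned by analogy with the closest known reactions. If it proves opposite, the enantiomeric ligand (commercial) is used with no other change. In step 8, TRIP is used as the enantiomer that delivers the drawn configuration (both are commercial).
- 1, 3 and 10 are taken as commercial.

## Steps

**Step 1**
Reactants: 1 5,7-dihydroxy-4H-chromen-4-one
Product: 2 5-hydroxy-7-[(triisopropylsilyl)oxy]-4H-chromen-4-one
Conditions: TIPSCl (1.1 equiv), imidazole, DMF, 0 °C to rt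
Reagents that add atoms: triisopropylsilyl chloride, CC(C)[Si](Cl)(C(C)C)C(C)C
Why: Silylation of a phenol; the 5-OH is held in a hydrogen bond to the C4 carbonyl and stays free, so only the more acidic, unchelated 7-OH reacts.

**Step 2**
Reactants: 2 5-hydroxy-7-[(triisopropylsilyl)oxy]-4H-chromen-4-one; 3 [4-(benzyloxy)phenyl]boronic acid
Product: 4 (2S)-2-[4-(benzyloxy)phenyl]-5-hydroxy-7-[(triisopropylsilyl)oxy]chroman-4-one
Conditions: Pd(OCOCF3)2 (5 mol %), (R)-t-BuPyOx [(R)-4-tert-butyl-2-(pyridin-2-yl)-4,5-dihydrooxazole] (6 mol %), NH4PF6 (30 mol %), H2O (5 equiv), ClCH2CH2Cl, 60 °C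
Reagents that add atoms: none
Why: Asymmetric conjugate addition of an arylboronic acid to a chromone under divalent palladium/pyridine–oxazoline catalysis (transmetalation, face-selective carbopalladation of C2=C3, protonolysis of the palladium enolate by water); the tert-butyl group of the ligand shields one face of the bound enone so that the aryl group arrives on the face that makes C2 (S), and the base-free medium keeps the flavanone from racemising by ring opening.

**Step 3**
Reactants: 4 (2S)-2-[4-(benzyloxy)phenyl]-5-hydroxy-7-[(triisopropylsilyl)oxy]chroman-4-one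
Product: 7 (2S)-2-[4-(benzyloxy)phenyl]-7-[(triisopropylsilyl)oxy]chroman-5-ol, via ethyl aryl carbonate 5 (not isolated), via ortho-quinone methide 6 (not isolated)
Conditions: ClCO2Et, Et3N, THF, 0 °C; then NaBH4, THF/H2O, 0 °C to rt
Reagents that add atoms: none
Why: Known deoxygenation of ortho-hydroxyaryl ketones through their aryl carbonates: hydride reduces the C4 ketone of 5, the carbonate moves to the benzylic oxygen and is expelled by the phenoxide to give 6, and a second hydride adds to C4; C2 is not involved and keeps its configuration, and the aryl silyl ether tolerates aqueous NaBH4.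

**Step 4**
Reactants: 7 (2S)-2-[4-(benzyloxy)phenyl]-7-[(triisopropylsilyl)oxy]chroman-5-ol
Product: 9 (2S)-5-(benzyloxy)-2-[4-(benzyloxy)phenyl]chroman-7-ol, via silyl ether 8 (not isolated)
Conditions: BnOH, PPh3, DIAD, THF, 0 °C to rt; then TBAF, THF, 0 °C; aq. NH4Cl quench
Reagents that add atoms: benzyl alcohol, OCc1ccccc1
Why: Mitsunobu etherification of the now unchelated 5-OH under neutral conditions that leave the aryl silyl ether alone, then fluoride cleavage of the Si–O bond; this gives the 5-O-benzyl/7-OH pattern that direct alkylation cannot give.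

**Step 5**
Reactants: 10 apigenin [5,7-dihydroxy-2-(4-hydroxyphenyl)-4H-chromen-4-one]
Product: 11 5,7-bis(benzyloxy)-2-[4-(benzyloxy)phenyl]-4H-chromen-4-one
Conditions: BnBr (4.5 equiv), K2CO3, Bu4NI (cat.), DMF, 80 °C
Reagents that add atoms: benzyl bromide, BrCc1ccccc1
Why: Williamson etherification; excess reagent and heat are used so that the chelated, sluggish 5-OH is also alkylated, and the flavone has no stereocentre or base-labile group.

**Step 6**
Reactants: 11 5,7-bis(benzyloxy)-2-[4-(benzyloxy)phenyl]-4H-chromen-4-one
Product: 13 5,7-bis(benzyloxy)-2-[4-(benzyloxy)phenyl]-3-hydroxy-4H-chromen-4-one, via 2,3-epoxyflavanone 12 (not isolated)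
Conditions: dimethyldioxirane (acetone solution, excess), CH2Cl2, 0 °C to rt; then p-TsOH·H2O (cat.), CH2Cl2, rt
Reagents that add atoms: dimethyldioxirane, CC1(C)OO1
Why: Epoxidation of the flavone C2=C3 bond by the neutral electrophilic dioxirane, then acid-catalysed opening of 12 at C2 (benzylic and stabilised by O1) and loss of H3 to give the enol, which is the flavonol; the 3-OH becomes the only free hydroxyl.

**Step 7**
Reactants: 13 5,7-bis(benzyloxy)-2-[4-(benzyloxy)phenyl]-3-hydroxy-4H-chromen-4-one
Product: 15 5,7-bis(benzyloxy)-2-[4-(benzyloxy)phenyl]-2-methoxychromane-3,4-dione (racemic), via C3 methyl hemiketal 14 (not isolated)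
Conditions: PhI(OAc)2 (1.1 equiv), MeOH/CH2Cl2 (3:1), 0 °C to rt; then evaporation, toluene, 4 Å molecular sieves, 80 °C, concentration under vacuum; stored and handled dry
Reagents that add atoms: methanol, CO
Why: Oxidation of a flavonol with a trivalent-iodine reagent in methanol: the enolic 3-OH exchanges a ligand at iodine and methanol attacks C2 with loss of iodobenzene (umpolung of the enol), which makes the C3 ketone; in methanol this very electrophilic, non-enolisable carbonyl rests as hemiketal 14, a reversible adduct that loses its methanol on heating in toluene over sieves and leaves the anhydrous dione 15. The configuration at C2 is irrelevant because C2 is rewritten in step 8, and the methoxy group at C2 prevents ring contraction to a benzofuranone.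

**Step 8**
Reactants: 9 (2S)-5-(benzyloxy)-2-[4-(benzyloxy)phenyl]chroman-7-ol; 15 5,7-bis(benzyloxy)-2-[4-(benzyloxy)phenyl]-2-methoxychromane-3,4-dione
Product: 17 (2R,3R,2″S)-5,7,4′,5″,4‴-penta-O-benzyl ether of 18 (cis-fused ring D; free 3-OH), via C3 aryl carbinol 16 (not isolated)
Conditions: TRIP [3,3′-bis(2,4,6-triisopropylphenyl)-1,1′-binaphthyl-2,2′-diyl hydrogen phosphate] (10 mol %, the enantiomer that gives the 3R carbinol 16), 5 Å molecular sieves, toluene/CH2Cl2 (4:1), −20 °C to rt
Reagents that add atoms: none
Why: Proposed new method: a chiral Brønsted acid catalysed formal (3+2) annulation of a phenol, used as a C,O-bis-nucleophile (C8″ and O7″), with a masked vicinal tricarbonyl; the closest known reaction types are the acid-promoted condensation of phenols with ninhydrin and other 1,2-dicarbonyl compounds to fused dihydrobenzofuran (hemi)ketals and the chiral phosphoric acid catalysed ortho Friedel–Crafts hydroxyalkylation of phenols and naphthols with activated ketones. Mechanistically, the acid bridges the 7″-OH of 9 (P=O···H–O) and the free C3 carbonyl of dione 15 (P–OH···O=C), C8″ adds to C3 to give carbinol 16, and acid-induced ionisation of the C2–OMe bond (oxocarbenium stabilised by O1 and the 4-benzyloxyphenyl group) is followed by capture by O7″, a 5-exo-trig closure of ring D, while the sieves keep water from the dione and take up the methanol set free. C3 is set (R) in the C–C bond-forming transition state by the catalyst, with the remote C2″ as a bystander. C2 is set (R) by the ring, because the five-membered ketal can only close cis on ring C, so the labile C2 centre of 15 is erased and rewritten. C8″ is preferred over C6″ because the methylene of the 5″-O-benzyl group must point toward C6″ (the other in-plane rotamer collides with C4″H2), whereas O1″ next to C8″ has its substituent tied back in ring C″; C8″ is also where 5,7-di-O-alkyl flavans are known to react with electrophiles. C3 is attacked rather than C4 because C4 is a vinylogous carbonate deactivated by the 5,7-dialkoxy ring A, while C3 is flanked by a carbonyl and a ketal carbon. An oxygen-first sequence (mixed ketal at C2, then intramolecular attack of C8″ on C3) would lead to the same product under the same control element.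

**Step 9**
Reactants: 17 (2R,3R,2″S)-5,7,4′,5″,4‴-penta-O-benzyl ether of 18
Product: 18 CNP0208300.2, the (2R,3R,2″S) target
Conditions: H2 (1 atm), Pd(OH)2/C, THF/MeOH (1:1), rt
Reagents that add atoms: none
Why: Hydrogenolysis of aryl benzyl ethers under neutral conditions; these O–CH2Ph bonds should cleave well before the hindered benzylic ketal at C2, the tertiary carbinol at C3 or the ring ether C2″–O1″, and the C4 ketone is a deactivated vinylogous ester, so no stereocentre is touched.

## Compound list

1 | 5,7-dihydroxy-4H-chromen-4-one | O=c1ccoc2cc(O)cc(O)c12 | starting material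
2 | 5-hydroxy-7-[(triisopropylsilyl)oxy]-4H-chromen-4-one | O=c1ccoc2cc(O[Si](C(C)C)(C(C)C)C(C)C)cc(O)c12 | intermediate
3 | [4-(benzyloxy)phenyl]boronic acid | OB(O)c1ccc(OCc2ccccc2)cc1 | starting material
4 | (2S)-2-[4-(benzyloxy)phenyl]-5-hydroxy-7-[(triisopropylsilyl)oxy]chroman-4-one | O=C1C[C@@H](c2ccc(OCc3ccccc3)cc2)Oc2cc(O[Si](C(C)C)(C(C)C)C(C)C)cc(O)c12 | intermediate
5 | (2S)-2-[4-(benzyloxy)phenyl]-4-oxo-7-[(triisopropylsilyl)oxy]chroman-5-yl ethyl carbonate | CCOC(=O)Oc1cc(O[Si](C(C)C)(C(C)C)C(C)C)cc2O[C@H](c3ccc(OCc4ccccc4)cc3)CC(=O)c12 | intermediate (not isolated)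
6 | (2S)-2-[4-(benzyloxy)phenyl]-7-[(triisopropylsilyl)oxy]-2,3-dihydro-5H-chromen-5-one (ortho-quinone methide, C4=C4a) | O=C1C=C(O[Si](C(C)C)(C(C)C)C(C)C)C=C2O[C@H](c3ccc(OCc4ccccc4)cc3)CC=C12 | intermediate (not isolated)
7 | (2S)-2-[4-(benzyloxy)phenyl]-7-[(triisopropylsilyl)oxy]chroman-5-ol | Oc1cc(O[Si](C(C)C)(C(C)C)C(C)C)cc2O[C@H](c3ccc(OCc4ccccc4)cc3)CCc12 | intermediate
8 | (2S)-5-(benzyloxy)-2-[4-(benzyloxy)phenyl]-7-[(triisopropylsilyl)oxy]chromane | CC(C)[Si](Oc1cc(OCc2ccccc2)c2CC[C@@H](c3ccc(OCc4ccccc4)cc3)Oc2c1)(C(C)C)C(C)C | intermediate (not isolated)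
9 | (2S)-5-(benzyloxy)-2-[4-(benzyloxy)phenyl]chroman-7-ol | Oc1cc(OCc2ccccc2)c2CC[C@@H](c3ccc(OCc4ccccc4)cc3)Oc2c1 | intermediate
10 | apigenin, 5,7-dihydroxy-2-(4-hydroxyphenyl)-4H-chromen-4-one | O=c1cc(-c2ccc(O)cc2)oc2cc(O)cc(O)c12 | starting material
11 | 5,7-bis(benzyloxy)-2-[4-(benzyloxy)phenyl]-4H-chromen-4-one | O=c1cc(-c2ccc(OCc3ccccc3)cc2)oc2cc(OCc3ccccc3)cc(OCc3ccccc3)c12 | intermediate
12 | 5,7-bis(benzyloxy)-2-[4-(benzyloxy)phenyl]-2,3-epoxychroman-4-one (racemic) | O=C1c2c(OCc3ccccc3)cc(OCc3ccccc3)cc2OC2(c3ccc(OCc4ccccc4)cc3)OC12 | intermediate (not isolated)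
13 | 5,7-bis(benzyloxy)-2-[4-(benzyloxy)phenyl]-3-hydroxy-4H-chromen-4-one | O=c1c(O)c(-c2ccc(OCc3ccccc3)cc2)oc2cc(OCc3ccccc3)cc(OCc3ccccc3)c12 | intermediate
14 | 5,7-bis(benzyloxy)-2-[4-(benzyloxy)phenyl]-3-hydroxy-2,3-dimethoxychroman-4-one (C3 methyl hemiketal of 15; racemic, both C2/C3 diastereomers) | COC1(c2ccc(OCc3ccccc3)cc2)Oc2cc(OCc3ccccc3)cc(OCc3ccccc3)c2C(=O)C1(O)OC | intermediate (not isolated)
15 | 5,7-bis(benzyloxy)-2-[4-(benzyloxy)phenyl]-2-methoxychromane-3,4-dione (racemic) | COC1(c2ccc(OCc3ccccc3)cc2)Oc2cc(OCc3ccccc3)cc(OCc3ccccc3)c2C(=O)C1=O | intermediate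
16 | (3R)-3-{(2S)-5-(benzyloxy)-2-[4-(benzyloxy)phenyl]-7-hydroxychroman-8-yl}-5,7-bis(benzyloxy)-2-[4-(benzyloxy)phenyl]-3-hydroxy-2-methoxychroman-4-one (both C2 epimers) | COC1(c2ccc(OCc3ccccc3)cc2)Oc2cc(OCc3ccccc3)cc(OCc3ccccc3)c2C(=O)[C@]1(O)c4c(O)cc(OCc5ccccc5)c5CC[C@@H](c6ccc(OCc7ccccc7)cc6)Oc45 | intermediate (not isolated)
17 | (2R,3R,2″S)-penta-O-benzyl ether of 18: 5,7-bis(benzyloxy)-2-[4-(benzyloxy)phenyl]-3-hydroxychroman-4-one whose C2 is bonded to O7″ and whose C3 is bonded to C8″ of (2″S)-5″-(benzyloxy)-2″-[4-(benzyloxy)phenyl]chromane, ring D cis-fused | O=C1c2c(OCc5ccccc5)cc(OCc5ccccc5)cc2O[C@@]2(c3ccc(OCc5ccccc5)cc3)Oc3cc(OCc5ccccc5)c4c(c3[C@@]12O)O[C@H](c1ccc(OCc5ccccc5)cc1)CC4 | intermediate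
18 | CNP0208300.2: (2R,3R)-3,5,7-trihydroxy-2-(4-hydroxyphenyl)chroman-4-one joined through C2–O7″ and C3–C8″ to (2″S)-5″-hydroxy-2″-(4-hydroxyphenyl)chromane | O=C1c2c(O)cc(O)cc2O[C@@]2(c3ccc(O)cc3)Oc3cc(O)c4c(c3[C@@]12O)O[C@H](c1ccc(O)cc1)CC4 | target

## Step count and least certain steps

Total step count: 9. Longest linear sequence: 6 steps (steps 1, 2, 3, 4, 8, 9); the electrophile branch (steps 5, 6, 7) joins at step 8.

**Step 8 (key step, proposed new method).** Three things may go wrong. The first is poor facial selectivity at C3, because the stereogenic C2 of 15 may impose its own bias on the attack, or because an uncatalysed or reversible Friedel–Crafts pathway competes. The second is attack through C6″ in place of C8″. The third is stalling before ketal exchange, since the oxocarbenium at C2 is only moderately stabilised. Fallback with known reactions, as a stepwise polar union that gives up catalyst control: it sets out from 9. Bromination ortho to the free phenol with N-bromosuccinimide at −78 °C should give (2S)-5-(benzyloxy)-2-[4-(benzyloxy)phenyl]-8-bromochroman-7-ol F1. Methoxymethylation gives the bromo ether (2S)-5-(benzyloxy)-2-[4-(benzyloxy)phenyl]-8-bromo-7-(methoxymethoxy)chromane F2. Bromine–lithium exchange with n-BuLi at −78 °C and addition of the aryllithium to the C3 carbonyl of 15 gives the methoxymethyl-protected carbinol F3 as a mixture at C2 and C3. Acid in methanol removes the methoxymethyl group and closes ring D, which gives 17 together with its (2S,3S,2″S) diastereomer F4. The two differ as diastereomers because of C2″ and are separated by chromatography. The fallback comes back to the route at 17.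

**Step 2.** The chelated 5-hydroxychromone and the electron-rich boronic acid may give low conversion (protodeboronation, slow carbopalladation) or insufficient enantioselectivity, and traces of fluoride from the hexafluorophosphate may start desilylation. Fallback by resolution in place of asymmetric catalysis: it sets out from 2 and 3. Addition with an achiral catalyst, Pd(OCOCF3)2 with 2,2′-bipyridine, gives the racemic flavanone F5, which is resolved by preparative chromatography on a chiral phase. The (2S) enantiomer is 4, where the fallback rejoins the route. The (2R) enantiomer F6 is racemised with a tertiary amine base through reversible ring opening and recycled.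

**Step 3.** Erosion of the C2 configuration by amine-induced ring opening during carbonate formation, incomplete collapse to the quinone methide (the reaction stops at the flavan-4-ol stage), or partial loss of the silyl group. Fallback by a different deoxygenation: it sets out from 4. Condensation with p-toluenesulfonyl hydrazide gives the tosylhydrazone F7, and reduction with catecholborane followed by sodium acetate replaces C=N by CH2 with loss of sulfinate and nitrogen. It comes back at 7.

**Step 7.** Over-oxidation of the electron-rich benzyloxy rings by the iodine reagent, ring contraction if water competes with methanol at C2, or incomplete release of methanol from the hemiketal and re-addition of moisture to the dione during isolation. Fallback by epoxide methanolysis and alcohol oxidation in place of enol umpolung, which delivers the dione from an aprotic medium: it sets out from 11. Epoxide 12 is isolated after the dioxirane stage of step 6 and opened with methanol at C2 to trans-5,7-bis(benzyloxy)-2-[4-(benzyloxy)phenyl]-3-hydroxy-2-methoxychroman-4-one F8. The secondary alcohol is then oxidised with Dess–Martin periodinane in dry CH2Cl2. This gives the dione directly, and the fallback comes back to the route at 15.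

**Step 9.** Over-reduction, that is hydrogenolysis of the benzylic ketal C2–O bonds or of C2″–O1″ once the phenols are free, or incomplete cleavage of the hindered 5- and 5″-O-benzyl groups. Fallback by Lewis-acid dealkylation in place of hydrogenolysis: it sets out from 17. Treatment with BCl3 and pentamethylbenzene as cation scavenger in CH2Cl2 at −78 °C transfers the benzyl groups to the scavenger and gives 18 directly. This fallback makes no new compound (F0) and comes back at 18.

## Further compounds

F1 | step 8 | (2S)-5-(benzyloxy)-2-[4-(benzyloxy)phenyl]-8-bromochroman-7-ol | Oc1c(Br)c2O[C@H](c3ccc(OCc4ccccc4)cc3)CCc2c(OCc3ccccc3)c1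
F2 | step 8 | (2S)-5-(benzyloxy)-2-[4-(benzyloxy)phenyl]-8-bromo-7-(methoxymethoxy)chromane | COCOc1c(Br)c2O[C@H](c3ccc(OCc4ccccc4)cc3)CCc2c(OCc3ccccc3)c1
F3 | step 8 | 3-{(2S)-5-(benzyloxy)-2-[4-(benzyloxy)phenyl]-7-(methoxymethoxy)chroman-8-yl}-5,7-bis(benzyloxy)-2-[4-(benzyloxy)phenyl]-3-hydroxy-2-methoxychroman-4-one (mixture at C2 and C3) | COC1(c2ccc(OCc3ccccc3)cc2)Oc2cc(OCc3ccccc3)cc(OCc3ccccc3)c2C(=O)C1(O)c4c(OCOC)cc(OCc5ccccc5)c5CC[C@@H](c6ccc(OCc7ccccc7)cc6)Oc45
F4 | step 8 | (2S,3S,2″S) diastereomer of 17 | O=C1c2c(OCc5ccccc5)cc(OCc5ccccc5)cc2O[C@]2(c3ccc(OCc5ccccc5)cc3)Oc3cc(OCc5ccccc5)c4c(c3[C@]12O)O[C@H](c1ccc(OCc5ccccc5)cc1)CC4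
F5 | step 2 | racemic 2-[4-(benzyloxy)phenyl]-5-hydroxy-7-[(triisopropylsilyl)oxy]chroman-4-one | O=C1CC(c2ccc(OCc3ccccc3)cc2)Oc2cc(O[Si](C(C)C)(C(C)C)C(C)C)cc(O)c12
F6 | step 2 | (2R)-2-[4-(benzyloxy)phenyl]-5-hydroxy-7-[(triisopropylsilyl)oxy]chroman-4-one | O=C1C[C@H](c2ccc(OCc3ccccc3)cc2)Oc2cc(O[Si](C(C)C)(C(C)C)C(C)C)cc(O)c12
F7 | step 3 | N′-{(2S)-2-[4-(benzyloxy)phenyl]-5-hydroxy-7-[(triisopropylsilyl)oxy]chroman-4-ylidene}-4-methylbenzenesulfonohydrazide | Cc1ccc(cc1)S(=O)(=O)NN=C1C[C@@H](c2ccc(OCc3ccccc3)cc2)Oc2cc(O[Si](C(C)C)(C(C)C)C(C)C)cc(O)c12
F8 | step 7 | trans-5,7-bis(benzyloxy)-2-[4-(benzyloxy)phenyl]-3-hydroxy-2-methoxychroman-4-one (racemic) | COC1(c2ccc(OCc3ccccc3)cc2)Oc2cc(OCc3ccccc3)cc(OCc3ccccc3)c2C(=O)C1O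
F0 | step 9 | none | none
A1 | alternative 1 | (2S)-5,7-bis(benzyloxy)-2-[4-(benzyloxy)phenyl]-8-bromochromane | Brc1c(OCc2ccccc2)cc(OCc2ccccc2)c2CC[C@@H](c3ccc(OCc4ccccc4)cc3)Oc12
A2 | alternative 1 | 3-{(2S)-5,7-bis(benzyloxy)-2-[4-(benzyloxy)phenyl]chroman-8-yl}-5,7-bis(benzyloxy)-2-[4-(benzyloxy)phenyl]-3-hydroxy-2-methoxychroman-4-one (mixture at C2 and C3) | COC1(c2ccc(OCc3ccccc3)cc2)Oc2cc(OCc3ccccc3)cc(OCc3ccccc3)c2C(=O)C1(O)c4c(OCc5ccccc5)cc(OCc5ccccc5)c5CC[C@@H](c6ccc(OCc7ccccc7)cc6)Oc45
A3 | alternative 2 | 2-aryl-3-aroylbenzofuran: flavan 9 annulated at O7″/C8″ by a furan bearing 4-(benzyloxy)phenyl on the O-bound carbon and a 2-hydroxy-4,6-bis(benzyloxy)benzoyl group on the other | O=C(c1c(O)cc(OCc2ccccc2)cc1OCc1ccccc1)c1c(-c2ccc(OCc3ccccc3)cc2)oc2cc(OCc3ccccc3)c3c(c12)O[C@H](c1ccc(OCc2ccccc2)cc1)CC3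
A4 | alternative 3 | cis-fused tetracyclic ketal from 15 and phloroglucinol: 17 without ring C″ and ring B″, with two free phenols on the new arene (racemic) | O=C1c2c(OCc5ccccc5)cc(OCc5ccccc5)cc2OC2(c3ccc(OCc5ccccc5)cc3)Oc3cc(O)cc(O)c3C12O
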